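## Structural features

The target (18) is a coumaronochromone. A 5,7-dihydroxychromone (rings A and C) is tied to a benzene ring B through an oxygen (C2–O–C2') and a direct C3–C1' bond, so a furan (ring D) lies between them and the four rings form one flat conjugated system. A fifth ring, a 2,3-dihydrofuran (ring E), is fused to the C3'–C4' edge of ring B, with its oxygen on C4' and its CH2 on C3'. Ring B is therefore a 1,2,3,4-tetrasubstituted benzene in the order C, O, C, O, with only C5'–H and C6'–H left. There is one stereocentre, the S-configured O–CH of ring E, between the benzylic CH2 and the tertiary carbinol C(CH3)2OH. It has no neighbouring stereocentre and no resident directing group, so the whole stereochemical task is absolute control at one carbon. The fragile points are the tertiary alcohol (loss of water under strong acid), the 2-oxygenated chromone (a vinylogous carbonate that opens with hard nucleophiles) and the electron-rich free phenols. The real difficulty is to place two different oxygen heterocycles correctly on the crowded ring B and to make the lone stereocentre enantioselectively. The plan uses the C2–C3 bond of ring E: the benzylic CH2 is introduced as a carbene carbon on C3' (the masked aldehyde of a 2,6-dioxygenated benzaldehyde), and the O–CH is the OCH2 of an ether on C4', so one C–H alkylation closes ring E and creates the stereocentre.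

## Logic of the disconnections

18 to 17: the two O–CH2Ph bonds on the C5 and C7 oxygens are cut. The phloroglucinol-type phenols would compete as nucleophiles and be oxidised in the steps before, and benzyl comes off under neutral hydrogenolysis that spares the tertiary alcohol. Nothing is gained in skeleton. The forward step must cleave only benzylic C–O bonds and leave the aryl–O bonds of rings D and E alone.

17 to 16: the C3–C1' bond of ring D is cut. Ring B has a single free position ortho to the bridging oxygen, so the closure can go only one way and needs no halogen. The pentacycle falls into two bicyclic halves held by one ether bond. The forward step is a twofold C–H coupling that has to tolerate a free tertiary alcohol and two benzyl ethers.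

16 to 10 and 15: the C2–O aryl ether bond is cut. C2 of a chromone that carries a leaving group is a vinylogous acyl electrophile, so the bond forms by addition–elimination. This is the convergent point, with two fragments of similar size. The forward step requires that only the phenol of 10 reacts and that the leaving group departs at ambient temperature.

15 to 14: the two S–O bonds are cut. The sulfide is the stable storage form and is raised to the leaving-group oxidation level only when needed. The oxidant must leave the benzyl ethers and the enone untouched.

14 to 13: the S–CH3 bond is cut. Alkylation has to occur on sulfur and not on the C4 oxygen, which the soft sulfur centre ensures.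

13 to 12: the C2–C3 and O1–C2 bonds of ring C are cut, removing a one-carbon thiocarbonyl unit. The pyranone and its C2 heteroatom handle then come from an ortho-hydroxyaryl methyl ketone in one operation. The forward step needs a ketone enolate and a free ortho phenol.

12 to 11: two O–CH2Ph bonds are cut. The third hydroxyl must stay free for ring C, and the hydrogen bond to the ketone provides that selectivity.

10 to 9: the two O–Si bonds are cut. This step only unmasks the nucleophilic phenol and the tertiary alcohol and must not touch the stereocentre.

9 to 7, through transient 8: the C2–C3 bond of ring E is cut, with C3 traced to a carbene carbon and C2 to an ether OCH2. This removes the ring and the only stereocentre at once and leaves a flat, achiral benzaldehyde derivative. The forward step has to deliver site selectivity (only the OCH2 hydrogens) and enantioselectivity from the catalyst alone, which is why every other oxygen substituent near the carbene carries no C–H next to oxygen.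

7 to 5 and 6: the C=N bond is cut. The sulfonyl hydrazone is the bench-stable diazo precursor. The condensation must be neutral enough to keep both silyl ethers.

5 to 3, through 4: the two O–Si bonds are cut. Silyl groups are chosen because they offer no hydrogen for abstraction. The forward step must silylate a phenol and a hindered tertiary alcohol without touching the aldehyde.

3 to 1 and 2: the aryl O–CH2 bond is cut. This desymmetrises the two hydroxyls of 1 and installs the whole three-carbon side chain from an achiral piece. The forward step must stop at mono-alkylation.

## Other disconnections considered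

Alternative 1: Ring B is taken apart at C1'–C2', C2'–C3' and C4'–C5'. The forward step is a photochemical Wolff rearrangement of the dienyl diazo ketone A2, (E)-4-[5,7-bis(benzyloxy)-4-oxochromen-3-yl]-1-diazobut-3-en-2-one, to a vinylketene. This adds the siloxyalkyne A3, (R)-triisopropyl{[3-(2,2,5,5-tetramethyl-1,3-dioxolan-4-yl)prop-1-yn-1-yl]oxy}silane, and the cyclobutenone opens and recloses to the isoflavone A1 (free 2'-OH, 4'-silyloxy, acetonide side chain on C3').
- In its favour: the mechanism fixes the substitution pattern of ring B, the two oxygens arrive already differentiated, and the stereocentre comes from a well-tried source such as asymmetric dihydroxylation. On regiochemical certainty and on independence from a specialised chiral catalyst it is the equal or the better of the chosen plan.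
- Against it here: after A1 both heterocycles are still open. Ring D needs an oxidative closure of the 2'-hydroxyisoflavone. Ring E must close by displacement at the secondary carbinol with inversion (which is why A1 carries the R diol for an S target), in competition with reaction at the tertiary centre. The chromone is a strong ultraviolet chromophore and a possible 2π partner in the irradiation. A2 and A3 each need several steps, and siloxyalkynes are sensitive.
- Comparison: in structure it is more general. In mechanism it is a chain of four pericyclic events where the chosen plan has one radical hydrogen transfer and substitution. In step count it is clearly longer, because the chosen plan buys ring B intact as 1.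

Alternative 2: The cut is the C3–C1' bond of ring D. The forward step is palladation of chromone C3 and of the one free ortho C–H of the aryloxy ring by Pd(OAc)2 with AgOAc in pivalic acid, followed by reductive elimination to A4, the 5,7-di-O-benzyl target, which is identical with 17.
- In its favour: it joins two halves of similar size, needs no halogen, and has no regiochemical choice to make.
- Against it here: taken as the strategy-bearing step it creates no stereocentre and leaves the origin of the chiral arm open. It also uses stoichiometric silver and hot acid next to a tertiary alcohol.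
- Comparison: this is the same closure as step 11 of the chosen route, passing through the same compounds 16 and 17, so on this bond the two plans are equal. They differ only in how 10 is made. A plan centred on this closure would most likely reach 10 from the prenylated resorcinol A5, 2-(3-methylbut-2-en-1-yl)benzene-1,3-diol, by asymmetric dihydroxylation and cyclisation. That is better precedented for stereocontrol and in this respect the equal or the better. It needs the two phenols of A5 to be told apart and is longer than the five steps from 1 to 10.

Alternative 3: The cuts are O1–C8a and C4–C4a of ring C. In the forward step CsF releases 3,5-bis(benzyloxy)benzyne from the silyl triflate A7, 3,5-bis(benzyloxy)-2-(trimethylsilyl)phenyl trifluoromethanesulfonate. The enolate oxygen of the benzofuranone ester A8 (methyl 2-oxo-2,3-dihydrobenzofuran-3-carboxylate carrying ring E with a triethylsilyl-protected carbinol) adds to the aryne carbon remote from the flanking benzyloxy group. The aryl anion then attacks the ester to close the pyranone and give A6, the 5,7-di-O-benzyl, O-triethylsilyl target.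
- In its favour: the known preference of 3-alkoxyarynes for attack meta to the alkoxy group matches the 5,7 pattern. The late stage needs neither palladium nor an oxidant and is mild towards the masked tertiary alcohol. On these two points it is the better of the two plans.
- Against it here: the nucleophile is an ambident, malonate-like enolate, for which C-arylation and insertion of the aryne into the C–C(O) bond are the usual paths. The lactone carbonyl is a second electrophile for the aryl anion. A8 must already hold rings B and E with the stereocentre plus the lactone ester, so it is harder to make than 10, and A7 needs several steps of its own.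
- Comparison: the stereocentre problem is the same in both plans, since the carbene closure could supply the arm of A8 as well, so there they are equal. The chemoselectivity risk sits at the decisive, most convergent step, and the step count is higher.

Key step: step 4

Remarks on the chemistry:
- Isoflavonoid numbering (C2, C3, C1'–C6') is used for the target and benzofuran numbering for the arm.
- The stereocentre is S in 18 (ranking O > C(CH3)2O > CH2 > H). The ranking is the same in 9, 10, 16 and 17, so the descriptor does not change along the route.
- Co(Por*) is the divalent cobalt complex of the dianion of 5,15-bis[2,6-bis(2,2-dimethylcyclopropanecarboxamido)phenyl]-10,20-bis(3,5-di-tert-butylphenyl)porphyrin, with all four cyclopropane stereocentres of one configuration.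
- Assumption: the ligand antipode that leads to (S)-9 is used. Both antipodes are available from the enantiomeric amides, and the sense of induction has to be assigned on the first run.
- The phenol silyl group in the precursor is triisopropylsilyl rather than tert-butyldimethylsilyl. An aryl tert-butyldimethylsilyl ether ortho to a hydrazone anion under Cs2CO3 is exposed to cleavage and to silyl transfer. The bulkier group resists both and still has no C–H next to oxygen.

## Route

Step 1
Reactants: 1 2,6-dihydroxybenzaldehyde; 2 2,2-dimethyloxirane
Product: 3 2-hydroxy-6-(2-hydroxy-2-methylpropoxy)benzaldehyde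
Conditions: 2 (1.5 equiv), K2CO3 (0.5 equiv), DMF, 80 °C, sealed tube
Reagents that add atoms: none
Why: Phenoxide opening of the epoxide at its unhindered CH2 (epoxide variant of the Williamson ether synthesis). With substoichiometric base the more acidic 1 holds the negative charge, and the remaining hydroxyl of 3 is hydrogen-bonded to the aldehyde and poorly nucleophilic, which favours mono-alkylation.

Step 2
Reactants: 3 2-hydroxy-6-(2-hydroxy-2-methylpropoxy)benzaldehyde
Product: 5 2-[2-(tert-butyldimethylsilyloxy)-2-methylpropoxy]-6-(triisopropylsilyloxy)benzaldehyde, via mono-triisopropylsilyl ether 4 (not isolated)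
Conditions: 2,6-lutidine (4 equiv), TIPSOTf (1.05 equiv), CH2Cl2, −78 to 0 °C; then TBSOTf (1.5 equiv), 0 °C to rt
Reagents that add atoms: triisopropylsilyl trifluoromethanesulfonate, CC(C)[Si](OS(=O)(=O)C(F)(F)F)(C(C)C)C(C)C; tert-butyldimethylsilyl trifluoromethanesulfonate, CC(C)(C)[Si](C)(C)OS(=O)(=O)C(F)(F)F
Why: Silylation with silyl triflates and a hindered pyridine base: the bulky triisopropylsilyl triflate takes the phenol and hardly touches the tertiary alcohol in the cold, then the smaller tert-butyldimethylsilyl triflate caps the tertiary alcohol. The aldehyde has no α-hydrogen and is inert.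

Step 3
Reactants: 5 2-[2-(tert-butyldimethylsilyloxy)-2-methylpropoxy]-6-(triisopropylsilyloxy)benzaldehyde; 6 p-toluenesulfonyl hydrazide
Product: 7 (E)-N'-{2-[2-(tert-butyldimethylsilyloxy)-2-methylpropoxy]-6-(triisopropylsilyloxy)benzylidene}-4-methylbenzenesulfonohydrazide
Conditions: 6 (1.05 equiv), MeOH–THF, rt
Reagents that add atoms: none
Why: Condensation of an aldehyde with a sulfonyl hydrazide to the hydrazone, which settles in the more stable E form. No acid or base is added, so both silyl ethers survive.

Step 4
Reactants: 7 (E)-N'-{2-[2-(tert-butyldimethylsilyloxy)-2-methylpropoxy]-6-(triisopropylsilyloxy)benzylidene}-4-methylbenzenesulfonohydrazide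
Product: 9 (S)-2-[2-(tert-butyldimethylsilyloxy)propan-2-yl]-4-(triisopropylsilyloxy)-2,3-dihydrobenzofuran, via aryldiazomethane 8 (not isolated)
Conditions: Co(Por*) (2–5 mol %), Cs2CO3 (2 equiv), toluene, 40 °C, N2
Reagents that add atoms: none
Why: Cs2CO3 deprotonates the sulfonyl hydrazone and the salt loses p-toluenesulfinate (Bamford–Stevens reaction) to release aryldiazomethane 8 slowly, which keeps its concentration low and holds back azine formation. The divalent cobalt metalloradical Co(Por*) takes up 8 with loss of N2 and becomes a trivalent cobalt species with an α-cobalt benzyl radical. This radical abstracts a hydrogen from the OCH2 group through a six-membered transition state (1,5-hydrogen atom transfer), and the α-aryloxyalkyl radical then attacks the cobalt-bound carbon, forming the C2–C3 bond and returning divalent cobalt. The closest known reaction type is the enantioselective intramolecular 1,5-C–H alkylation of aryldiazomethanes generated from N-tosylhydrazones under chiral cobalt amidoporphyrin metalloradical catalysis, which gives 2-substituted five-membered benzo-fused heterocycles. The dihydrofuran ring closes in the 5-exo-tet mode, as a homolytic substitution at carbon with cobalt as the leaving group. The new C2 stereocentre is set by the catalyst alone: the amide N–H groups and cyclopropyl walls of Por* hold the prochiral α-oxy radical so that one face meets the Co–C bond, and the ligand antipode is chosen for S. Site selectivity is required and is secured by the 1,5 geometry, by the weakening of the OCH2 C–H bonds through the adjacent oxygen, and by the fact that neither silyl group has a C–H next to oxygen or within 1,5 reach. The triisopropylsilyl ether on the phenol is there to withstand Cs2CO3 and to resist silyl transfer to the hydrazone anion, either of which would release a phenoxide next to the diazo carbon.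

Step 5
Reactants: 9 (S)-2-[2-(tert-butyldimethylsilyloxy)propan-2-yl]-4-(triisopropylsilyloxy)-2,3-dihydrobenzofuran
Product: 10 (S)-2-(2-hydroxypropan-2-yl)-2,3-dihydrobenzofuran-4-ol
Conditions: Bu4NF (3 equiv), THF, 0 °C to 40 °C; aqueous work-up
Reagents that add atoms: none
Why: Fluoride-mediated desilylation, driven by the strong Si–F bond, removes the aryl silyl ether at once and the tertiary alkyl silyl ether on warming. No bond to the stereocentre is broken.

Step 6
Reactants: 11 1-(2,4,6-trihydroxyphenyl)ethanone
Product: 12 1-[2,4-bis(benzyloxy)-6-hydroxyphenyl]ethanone
Conditions: BnBr (2.05 equiv), K2CO3 (2.2 equiv), DMF, rt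
Reagents that add atoms: benzyl bromide, BrCc1ccccc1
Why: Williamson ether synthesis. The para hydroxyl and one ortho hydroxyl are benzylated, while the last ortho hydroxyl is held by its hydrogen bond to the ketone and stays free when the bromide is limited to two equivalents.

Step 7
Reactants: 12 1-[2,4-bis(benzyloxy)-6-hydroxyphenyl]ethanone
Product: 13 5,7-bis(benzyloxy)-4-hydroxy-2H-chromene-2-thione
Conditions: KOtBu (3 equiv), CS2 (2 equiv), THF, 0 °C to rt; then 10% aq. H2SO4
Reagents that add atoms: carbon disulfide, S=C=S
Why: Claisen-type condensation of the ketone enolate with CS2 gives a β-keto dithioacid, which on acidification is closed by the ortho phenol with loss of H2S. This is the established entry to 2-thio-substituted chromones from ortho-hydroxyacetophenones.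

Step 8
Reactants: 13 5,7-bis(benzyloxy)-4-hydroxy-2H-chromene-2-thione
Product: 14 5,7-bis(benzyloxy)-2-(methylthio)-4H-chromen-4-one
Conditions: MeI (1.2 equiv), K2CO3 (1.5 equiv), acetone, rt
Reagents that add atoms: iodomethane, CI
Why: S-alkylation of the ambident thione anion at its soft sulfur centre, which fixes the 4-chromone tautomer.

Step 9
Reactants: 14 5,7-bis(benzyloxy)-2-(methylthio)-4H-chromen-4-one
Product: 15 5,7-bis(benzyloxy)-2-(methylsulfonyl)-4H-chromen-4-one
Conditions: mCPBA (2.3 equiv), CH2Cl2, 0 °C to rt; Na2S2O3/NaHCO3 wash
Reagents that add atoms: 3-chloroperoxybenzoic acid, OOC(=O)c1cccc(Cl)c1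
Why: Peracid oxidation of the sulfide through the sulfoxide to the sulfone. The electron-poor enone and the benzyl ethers are not attacked.

Step 10
Reactants: 10 (S)-2-(2-hydroxypropan-2-yl)-2,3-dihydrobenzofuran-4-ol; 15 5,7-bis(benzyloxy)-2-(methylsulfonyl)-4H-chromen-4-one
Product: 16 (S)-5,7-bis(benzyloxy)-2-{[2-(2-hydroxypropan-2-yl)-2,3-dihydrobenzofuran-4-yl]oxy}-4H-chromen-4-one
Conditions: K2CO3 (1.5 equiv), dry MeCN, rt
Reagents that add atoms: none
Why: Addition–elimination at C2 of the 2-sulfonylchromone (conjugate addition of the phenoxide, then loss of methanesulfinate), a known route to 2-aryloxychromones. Carbonate deprotonates only the phenol, so the tertiary alcohol does not compete.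

Step 11
Reactants: 16 (S)-5,7-bis(benzyloxy)-2-{[2-(2-hydroxypropan-2-yl)-2,3-dihydrobenzofuran-4-yl]oxy}-4H-chromen-4-one
Product: 17 5,7-di-O-benzyl ether of the target, the (S)-coumaronochromone with benzyloxy groups on C5 and C7
Conditions: Pd(OAc)2 (10 mol %), AgOAc (2.5 equiv), PivOH, 100 °C
Reagents that add atoms: none
Why: Intramolecular dehydrogenative (twofold C–H) coupling of the kind established for 4-aryloxycoumarins and 2-aryloxychromones: divalent palladium palladates the electron-rich chromone C3, carboxylate-assisted metalation takes the only free ortho C–H of the aryloxy ring (C5 of the dihydrobenzofuran), and reductive elimination from the six-membered palladacycle closes the furan. Zerovalent palladium is returned to the divalent state by monovalent silver. The tertiary alcohol has no α-hydrogen to oxidise, and the stereocentre is remote.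

Step 12
Reactants: 17 5,7-di-O-benzyl ether of the target
Product: 18 the target, the (S)-5,7-dihydroxycoumaronochromone with the 2-(2-hydroxypropan-2-yl)-2,3-dihydrofuran fused at C3'–C4' (oxygen on C4')
Conditions: H2 (1 atm), 10% Pd/C, EtOAc–MeOH, rt
Reagents that add atoms: none
Why: Hydrogenolysis of the two benzyl ethers. The C2=C3 bond is part of the aromatic furan, the ring E oxygen sits on a non-benzylic carbon and the tertiary alcohol is inert, so only the benzylic C–O bonds are cleaved.

## Compound list

1 | 2,6-dihydroxybenzaldehyde | O=Cc1c(O)cccc1O | starting material
2 | 2,2-dimethyloxirane | CC1(C)CO1 | starting material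
3 | 2-hydroxy-6-(2-hydroxy-2-methylpropoxy)benzaldehyde | O=Cc1c(O)cccc1OCC(C)(C)O | intermediate
4 | 2-(2-hydroxy-2-methylpropoxy)-6-(triisopropylsilyloxy)benzaldehyde | O=Cc1c(O[Si](C(C)C)(C(C)C)C(C)C)cccc1OCC(C)(C)O | intermediate (not isolated)
5 | 2-[2-(tert-butyldimethylsilyloxy)-2-methylpropoxy]-6-(triisopropylsilyloxy)benzaldehyde | O=Cc1c(O[Si](C(C)C)(C(C)C)C(C)C)cccc1OCC(C)(C)O[Si](C)(C)C(C)(C)C | intermediate
6 | p-toluenesulfonyl hydrazide | Cc1ccc(cc1)S(=O)(=O)NN | starting material
7 | (E)-N'-{2-[2-(tert-butyldimethylsilyloxy)-2-methylpropoxy]-6-(triisopropylsilyloxy)benzylidene}-4-methylbenzenesulfonohydrazide | Cc1ccc(cc1)S(=O)(=O)N/N=C/c1c(O[Si](C(C)C)(C(C)C)C(C)C)cccc1OCC(C)(C)O[Si](C)(C)C(C)(C)C | intermediate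
8 | 1-[2-(tert-butyldimethylsilyloxy)-2-methylpropoxy]-2-(diazomethyl)-3-(triisopropylsilyloxy)benzene | [N-]=[N+]=Cc1c(O[Si](C(C)C)(C(C)C)C(C)C)cccc1OCC(C)(C)O[Si](C)(C)C(C)(C)C | intermediate (not isolated)
9 | (S)-2-[2-(tert-butyldimethylsilyloxy)propan-2-yl]-4-(triisopropylsilyloxy)-2,3-dihydrobenzofuran | CC(C)(O[Si](C)(C)C(C)(C)C)[C@@H]1Cc2c(O[Si](C(C)C)(C(C)C)C(C)C)cccc2O1 | intermediate
10 | (S)-2-(2-hydroxypropan-2-yl)-2,3-dihydrobenzofuran-4-ol | CC(C)(O)[C@@H]1Cc2c(O)cccc2O1 | intermediate
11 | 1-(2,4,6-trihydroxyphenyl)ethanone | CC(=O)c1c(O)cc(O)cc1O | starting material
12 | 1-[2,4-bis(benzyloxy)-6-hydroxyphenyl]ethanone | CC(=O)c1c(O)cc(OCc2ccccc2)cc1OCc1ccccc1 | intermediate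
13 | 5,7-bis(benzyloxy)-4-hydroxy-2H-chromene-2-thione | Oc1cc(=S)oc2cc(OCc3ccccc3)cc(OCc3ccccc3)c12 | intermediate
14 | 5,7-bis(benzyloxy)-2-(methylthio)-4H-chromen-4-one | CSc1cc(=O)c2c(OCc3ccccc3)cc(OCc3ccccc3)cc2o1 | intermediate
15 | 5,7-bis(benzyloxy)-2-(methylsulfonyl)-4H-chromen-4-one | CS(=O)(=O)c1cc(=O)c2c(OCc3ccccc3)cc(OCc3ccccc3)cc2o1 | intermediate
16 | (S)-5,7-bis(benzyloxy)-2-{[2-(2-hydroxypropan-2-yl)-2,3-dihydrobenzofuran-4-yl]oxy}-4H-chromen-4-one | CC(C)(O)[C@@H]1Cc2c(Oc3cc(=O)c4c(OCc5ccccc5)cc(OCc5ccccc5)cc4o3)cccc2O1 | intermediate
17 | 5,7-di-O-benzyl ether of the target | CC(C)(O)[C@@H]1Cc2c(ccc3c2oc2oc4cc(OCc5ccccc5)cc(OCc5ccccc5)c4c(=O)c23)O1 | intermediate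
18 | target CNP0193284.1, (S)-5,7-dihydroxycoumaronochromone with a 2-(2-hydroxypropan-2-yl)-2,3-dihydrofuran fused at C3'–C4' | CC(C)(O)[C@@H]1Cc2c(ccc3c2oc2oc4cc(O)cc(O)c4c(=O)c23)O1 | target

## Step count and risk

Total: 12 steps. Longest linear sequence: 8 steps (steps 1–5, then 10–12). The chromone arm is 4 steps (6–9) and joins at step 10.

Least certain steps:

Step 4 (key step). The carbene carbon is flanked by two ortho substituents, which may slow uptake of the diazo compound by cobalt and let azine formation or carbene dimerisation take over. The bulky silyloxy-bearing carbon next to the reacting CH2 may give poor facial discrimination in the ring-closing radical substitution. Premature loss of the aryl silyl group under carbonate would also stop the reaction.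
Fallback, from 1 back to 10, with ring E built by condensation and the stereocentre obtained by resolution:
- 1 is condensed with ethyl bromoacetate (K2CO3, DMF, 90 °C; O-alkylation followed by intramolecular aldol condensation, a Rap–Stoermer-type benzofuran synthesis) to give ethyl 4-hydroxybenzofuran-2-carboxylate F1.
- Conjugate reduction with Mg in MeOH, with ester exchange, gives racemic methyl 4-hydroxy-2,3-dihydrobenzofuran-2-carboxylate F2.
- Separation of the enantiomers on a chiral stationary phase gives methyl (S)-4-hydroxy-2,3-dihydrobenzofuran-2-carboxylate F3.
- Excess MeMgBr in THF at 0 °C (twofold Grignard addition) converts the ester into the tertiary alcohol, and the route is rejoined at 10.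

Step 11. The tertiary alcohol may lose water in hot pivalic acid, the second C–H metalation may be slow so that protodepalladation and decomposition compete, and silver may oxidise the electron-rich ring B.
Fallback, from 10 back to 17, replacing the twofold C–H coupling by a halide-based direct arylation under basic conditions:
- 10 is brominated ortho to the phenol with NBS and catalytic diisopropylamine in CH2Cl2 (amine-mediated ortho-selective phenol bromination) to give (S)-5-bromo-2-(2-hydroxypropan-2-yl)-2,3-dihydrobenzofuran-4-ol F4.
- F4 is joined to 15 as in step 10 to give (S)-5,7-bis(benzyloxy)-2-{[5-bromo-2-(2-hydroxypropan-2-yl)-2,3-dihydrobenzofuran-4-yl]oxy}-4H-chromen-4-one F5.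
- Intramolecular direct arylation (Pd(OAc)2, PCy3·HBF4, K2CO3, DMA, 110 °C; oxidative addition of zerovalent palladium into C–Br, then carboxylate-assisted C3–H metalation and reductive elimination) gives 17.

Step 1. Alkylation may run on to the second hydroxyl, or the hydrogen-bonded, conjugated phenoxide may open the epoxide too slowly while the volatile epoxide is lost.
Fallback, from 1 back to 3, using a reactive allylic electrophile and a later hydration:
- 1 is mono-alkylated with 3-chloro-2-methylprop-1-ene (K2CO3, DMF, 50 °C) to give 2-hydroxy-6-[(2-methylprop-2-en-1-yl)oxy]benzaldehyde F6.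
- Markovnikov hydration of the 1,1-disubstituted alkene under Mukaiyama conditions (Co(acac)2, PhSiH3, O2, THF, rt) gives 3. The aldehyde and free phenol are the points to watch in this hydration.

Step 2. Silylation of the hindered tertiary alcohol may stay incomplete, or silyl groups may scramble between the two oxygens.
Fallback, from 3 back to 10, leaving the tertiary alcohol free (alcohols are tolerated by the cobalt radical system):
- The sequence is stopped after the first silylation and 4 is isolated.
- 4 is condensed with 6 to give (E)-N'-[2-(2-hydroxy-2-methylpropoxy)-6-(triisopropylsilyloxy)benzylidene]-4-methylbenzenesulfonohydrazide F7.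
- Cyclisation as in step 4 gives (S)-2-[4-(triisopropylsilyloxy)-2,3-dihydrobenzofuran-2-yl]propan-2-ol F8.
- Bu4NF removes the single silyl group and gives 10.

## Further compounds

F1 | step 4 | ethyl 4-hydroxybenzofuran-2-carboxylate | CCOC(=O)c1cc2c(O)cccc2o1
F2 | step 4 | racemic methyl 4-hydroxy-2,3-dihydrobenzofuran-2-carboxylate | COC(=O)C1Cc2c(O)cccc2O1
F3 | step 4 | methyl (S)-4-hydroxy-2,3-dihydrobenzofuran-2-carboxylate | COC(=O)[C@@H]1Cc2c(O)cccc2O1
F4 | step 11 | (S)-5-bromo-2-(2-hydroxypropan-2-yl)-2,3-dihydrobenzofuran-4-ol | CC(C)(O)[C@@H]1Cc2c(O)c(Br)ccc2O1
F5 | step 11 | (S)-5,7-bis(benzyloxy)-2-{[5-bromo-2-(2-hydroxypropan-2-yl)-2,3-dihydrobenzofuran-4-yl]oxy}-4H-chromen-4-one | CC(C)(O)[C@@H]1Cc2c(Oc3cc(=O)c4c(OCc5ccccc5)cc(OCc5ccccc5)cc4o3)c(Br)ccc2O1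
F6 | step 1 | 2-hydroxy-6-[(2-methylprop-2-en-1-yl)oxy]benzaldehyde | O=Cc1c(O)cccc1OCC(C)=C
F7 | step 2 | (E)-N'-[2-(2-hydroxy-2-methylpropoxy)-6-(triisopropylsilyloxy)benzylidene]-4-methylbenzenesulfonohydrazide | Cc1ccc(cc1)S(=O)(=O)N/N=C/c1c(O[Si](C(C)C)(C(C)C)C(C)C)cccc1OCC(C)(C)O
F8 | step 2 | (S)-2-[4-(triisopropylsilyloxy)-2,3-dihydrobenzofuran-2-yl]propan-2-ol | CC(C)(O)[C@@H]1Cc2c(O[Si](C(C)C)(C(C)C)C(C)C)cccc2O1
A1 | alternative 1 | 5,7-bis(benzyloxy)-2'-hydroxy-4'-(triisopropylsilyloxy)isoflavone with the (R)-2,2,5,5-tetramethyl-1,3-dioxolan-4-ylmethyl group on C3' | O=c1c(-c2ccc(O[Si](C(C)C)(C(C)C)C(C)C)c(C[C@H]3OC(C)(C)OC3(C)C)c2O)coc2cc(OCc3ccccc3)cc(OCc3ccccc3)c12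
A2 | alternative 1 | (E)-4-[5,7-bis(benzyloxy)-4-oxo-4H-chromen-3-yl]-1-diazobut-3-en-2-one | [N-]=[N+]=CC(=O)/C=C/c1coc2cc(OCc3ccccc3)cc(OCc3ccccc3)c2c1=O
A3 | alternative 1 | (R)-triisopropyl{[3-(2,2,5,5-tetramethyl-1,3-dioxolan-4-yl)prop-1-yn-1-yl]oxy}silane | CC(C)[Si](OC#CC[C@H]1OC(C)(C)OC1(C)C)(C(C)C)C(C)C
A4 | alternative 2 | 5,7-di-O-benzyl ether of the target (identical with 17) | CC(C)(O)[C@@H]1Cc2c(ccc3c2oc2oc4cc(OCc5ccccc5)cc(OCc5ccccc5)c4c(=O)c23)O1
A5 | alternative 2 | 2-(3-methylbut-2-en-1-yl)benzene-1,3-diol | CC(C)=CCc1c(O)cccc1O
A6 | alternative 3 | 5,7-di-O-benzyl, O-triethylsilyl ether of the target | CC(C)(O[Si](CC)(CC)CC)[C@@H]1Cc2c(ccc3c2oc2oc4cc(OCc5ccccc5)cc(OCc5ccccc5)c4c(=O)c23)O1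
A7 | alternative 3 | 3,5-bis(benzyloxy)-2-(trimethylsilyl)phenyl trifluoromethanesulfonate | C[Si](C)(C)c1c(OCc2ccccc2)cc(OCc2ccccc2)cc1OS(=O)(=O)C(F)(F)F
A8 | alternative 3 | methyl 2-oxo-2,3-dihydrobenzofuran-3-carboxylate fused at C6–C7 with the (S)-2-[2-(triethylsilyloxy)propan-2-yl]-2,3-dihydrofuran ring (oxygen on C6) | COC(=O)C1C(=O)Oc2c1ccc1O[C@@H](Cc12)C(C)(C)O[Si](CC)(CC)CC
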